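**Remarks on the chemistry.** Ring carbons are numbered as in germacranolides: C1 (ketone), C4 (methyl-bearing alkene carbon), C5, C6 (lactone carbinol), C7 (ring-fusion carbon), C8 (ester carbinol), C10 (tertiary carbinol), C11–C13 (lactone carbons), C14 and C15 (methyls on C10 and C4). TBS is tert-butyldimethylsilyl. The C7 side chain is placed on the enone before the photochemical step, because alkylation next to the C8 silyloxy group on a ring would enter trans, whereas the target has the two groups cis.

## Analysis of the target

The target is a germacranolide: a ten-membered carbocycle (C1–C10) trans-fused at C6–C7 to an α-methylene-γ-butyrolactone (O–C6, C7, C11, C12, exocyclic C13). The ring carries a ketone at C1, a tertiary carbinol with a methyl group at C10, a trisubstituted C4=C5 alkene that is cis within the ring (4Z), and a tiglate on O8. The four stereocentres are 6R, 7R, 8R and 10R: the lactone oxygen on C6 is trans to the C7–C11 bond, the C8 ester oxygen is cis to it, and the C10 hydroxyl is 1,3-trans to O8. C6–C8 are contiguous, but C10 is separated from them by a methylene group, so no neighbouring group can set it. The α-methylene lactone is a Michael acceptor, the tertiary α-ketol can rearrange in base, the allylic C6–O bond can ionise in acid, a free C8 hydroxyl can translactonise onto C12, and ten-membered dienes of this kind cyclise transannularly. The difficulty is to make a ten-membered ring with a cis trisubstituted alkene and an oxidised C1/C10 pair without a macrocyclisation. The strategy reads the ring as two small rings: C1–C4, with oxygen on C1 and methyl on C4, are the atoms of 2-methylcyclobutanone, and C5–C10, with oxygen on C6 and methyl on C10, are those of a 3-methylcyclohex-2-enone whose alkene is C5=C10.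

## Retrosynthetic reasoning

**Ester at O8.** The tiglate is cut first, giving diol 28 and tiglic acid 29. It goes on last because it would not survive the enolate chemistry at C11. The forward acylation has to choose the secondary C8 hydroxyl over the tertiary C10 hydroxyl, which sterics should ensure.

**C1 ketone and C10 carbinol.** The C10–O bond of 28 (via its silyl ether 27) is cut back to the C1=C10 silyl enol ether of 25. The enol ether is a masked α-ketol: it protects the C1 ketone through every basic step and gives both oxygen functions in one Rubottom oxidation. The forward step must put oxygen on one face of C10 only, and the ring-locked trans enol ether offers only its outer face.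

**Exocyclic methylene.** C13 is removed from 25, leading to the saturated lactone 21. The methylene comes late because it is the most nucleophile-sensitive group. The forward sequence is hydroxymethylation (23) and dehydration.

**Lactone C–O bond and C6.** The acyl–oxygen bond of 21 is cut to hydroxy ester 20, and the C6–H bond is traced to the C6 ketone of dienone 19. The ketone is what links the ten-membered ring to an enone photosubstrate. The forward reduction must give the 6R alcohol, trans to the C7 side chain.

**Ten-membered ring.** In 19 the C4=C5 and C1=C10 double bonds are reconnected across the ring as the C5–C10 and C1–C4 single bonds of tricycle 18. This trades a medium ring for a strained bicyclo[2.2.0]hexane whose thermal opening is driven by relief of two four-membered rings. The forward opening must give the cis C4=C5 and trans C1=C10 isomer.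

**Key disconnection.** The central cyclobutane of 18 is cut at C4–C5 and C1–C10, giving enone 11 and silyloxycyclobutene 17. Both are small rings, and the two cuts fall exactly on the enone alkene and the enol ether alkene. The forward [2+2] photocycloaddition must be head to tail and must occur on the face of 11 opposite to its C7 and C8 substituents.

**Enone 11.** The C5=C10 bond is cut by ring-closing metathesis to diene ketone 10, which comes from Weinreb amide 9, silyl ether 8 and hydroxy diester 7. A desymmetrising aldol route to a simpler enone was set aside, because it gives neither reliable enantiopurity nor the C7 substituent.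

**C7–C11 bond.** In 7 the bond between C7 and the acetate unit is cut, giving β-hydroxy ester 4 and tert-butyl bromoacetate 5. A Fráter–Seebach alkylation sets C7 anti to the C8 hydroxyl in the open chain, which is the cis relationship on the later ring. The two esters of 7 differ (methyl and tert-butyl), so only the C6 carbonyl is converted further.

**β-Hydroxy ester 4.** The ester carbon is removed to epoxide 3 (carbonylation), and the isopropenyl group to (R)-epichlorohydrin 1, which supplies C8 in enantiopure form.

**Cyclobutene 17.** The Si–O bond is cut to 2-methylcyclobutanone 16, and the methyl group is removed via hydrazone 13 back to cyclobutanone 12.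

## Alternatives that were turned down

**Alternative 1:** The ring would be made by an anionic oxy-Cope ring expansion. The C8–C9 bond of the ten-membered ring is disconnected while C1–C6 is reconnected, leading back to a trans-1,2-dialkenylcyclohexenol. In the forward direction its potassium alkoxide rearranges through a chair to the ten-membered dienone A1 (C6 ketone, C8 ether, cis C4=C5, trans C1=C10). In its favour: the rearrangement is dependable, irreversible through enolate formation, and fixes both alkene geometries. It also delivers the C6 enolate regiospecifically, so C7 could be alkylated in the same flask. On alkene geometry it is stronger than the chosen route, which must earn the cis/trans pair from the way a strained ring opens. Against it: A1 has no oxygen at C1 or C10. The C1=C10 alkene would have to be epoxidised beside C4=C5 and then taken through opening and oxidation, in a ring type that cyclises transannularly under acid. The C7 side chain would also enter on the ten-membered ring, where its relationship to O8 is not controlled by a local model. In place of secure geometry, the chosen strategy offers C1 at the ketone oxidation level from the start, a built-in relay to C10, and C7 and C8 fixed before any ring exists.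

**Alternative 2:** The ring would be closed at C5–C6 by an intramolecular alkenylchromium addition (Nozaki–Hiyama–Kishi) of a cis alkenyl iodide to a C6 aldehyde, with the metal alkoxide closing the lactone, to give A2. In its favour: C7, C8, C10 and the C1 oxygen (as an acetonide with O10) are set in the open chain by acyclic methods, the cis alkene geometry is bought with the iodide, and no photochemistry is needed. On predictability of C10 and of the alkene it is stronger than the chosen route. Against it: the ring-forming step is a ten-membered macrocyclisation under transannular strain, needing high dilution and a large excess of a toxic divalent chromium salt. The C6 configuration is left to the ring. The linear precursor with four stereocentres and a trisubstituted iodoalkene is long before the ring exists. The chosen strategy instead assembles the whole carbocycle in two steps from two small rings.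

**Alternative 3:** A Paternò–Büchi reaction of an aldehyde (C8 as the formyl carbon) with furan A4 would give the exo oxetane A3, forming C7–C8 and the O–C6 bond. In its favour: the exo selectivity of this photoaldol is dependable, and for the C7/C8 pair it is as secure as the Fráter–Seebach alkylation used here. Against it: it sets only that pair. Induction from the distant C1/C10 acetonide is weak, so diastereomers are expected. The ten-membered ring, the cis C4=C5 alkene and the C11–C12 unit all remain to be made, by a later medium-ring closure with the problems of alternative 2. It spends a photochemical step on one bond, whereas the chosen route spends it on two bonds and the ring skeleton.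

Key step: step 11

## Route

Step 1
Reactants: 1 (R)-epichlorohydrin
Product: 3 (R)-2-(2-methylprop-2-en-1-yl)oxirane, via chlorohydrin 2 (not isolated)
Conditions: isopropenylmagnesium bromide, CuI (10 mol%), THF, −40 °C; then NaOH (aq), 25 °C
Reagents that add atoms: isopropenylmagnesium bromide, CC(=C)[Mg]Br
Why: Copper-catalysed Grignard opening occurs at the unsubstituted epoxide carbon and not at C–Cl, so the stereocentre is untouched; hydroxide then closes the chlorohydrin to the new terminal epoxide, and C8 keeps the configuration bought with 1.

Step 2
Reactants: 3 (R)-2-(2-methylprop-2-en-1-yl)oxirane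
Product: 4 methyl (R)-3-hydroxy-5-methylhex-5-enoate
Conditions: Co2(CO)8 (5 mol%), 3-hydroxypyridine (10 mol%), CO (40 bar), MeOH, THF, 65 °C
Reagents that add atoms: carbon monoxide, [C-]#[O+]; methanol, CO
Why: Cobalt-catalysed methoxycarbonylation of a terminal epoxide inserts CO at the unsubstituted C–O bond and leaves the carbinol centre unchanged.

Step 3
Reactants: 4 methyl (R)-3-hydroxy-5-methylhex-5-enoate; 5 tert-butyl bromoacetate
Product: 7 4-tert-butyl 1-methyl (2R)-2-[(1R)-1-hydroxy-3-methylbut-3-en-1-yl]butanedioate, via dilithium dianion 6 (not isolated)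
Conditions: LDA (2.2 equiv), THF, −78 → −20 °C; then 5, DMPU, −78 → −40 °C; AcOH quench
Reagents that add atoms: none
Why: Fráter–Seebach alkylation: the chelated alkoxide–enolate is attacked on the face away from the C9 chain, which sets C7 anti to the C8 hydroxyl in the open chain (cis on the later ring); the cold quench keeps the alkoxide from closing onto the new ester.

Step 4
Reactants: 7 4-tert-butyl 1-methyl (2R)-2-[(1R)-1-hydroxy-3-methylbut-3-en-1-yl]butanedioate
Product: 8 4-tert-butyl 1-methyl (2R)-2-[(1R)-1-(TBS-oxy)-3-methylbut-3-en-1-yl]butanedioate
Conditions: TBSOTf, 2,6-lutidine, CH2Cl2, −78 → 0 °C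
Reagents that add atoms: tert-butyldimethylsilyl triflate, CC(C)(C)[Si](C)(C)OS(=O)(=O)C(F)(F)F
Why: Standard silylation of a hindered secondary alcohol; it blocks lactonisation of O8 onto the tert-butyl ester.

Step 5
Reactants: 8 4-tert-butyl 1-methyl (2R)-2-[(1R)-1-(TBS-oxy)-3-methylbut-3-en-1-yl]butanedioate
Product: 9 tert-butyl (3R,4R)-4-(TBS-oxy)-3-[methoxy(methyl)carbamoyl]-6-methylhept-6-enoate
Conditions: MeNH(OMe)·HCl, AlMe3, CH2Cl2, 0 → 40 °C
Reagents that add atoms: N,O-dimethylhydroxylamine hydrochloride, CNOC.Cl
Why: Aluminium amide aminolysis (Weinreb amide formation) converts the methyl ester while the tert-butyl ester is too hindered to react; the conditions are not basic, so C7 is not epimerised.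

Step 6
Reactants: 9 tert-butyl (3R,4R)-4-(TBS-oxy)-3-[methoxy(methyl)carbamoyl]-6-methylhept-6-enoate
Product: 10 tert-butyl (3R,4R)-4-(TBS-oxy)-6-methyl-3-(prop-2-enoyl)hept-6-enoate
Conditions: vinylmagnesium bromide, THF, −20 → 0 °C; inverse quench into cold 1 M HCl
Reagents that add atoms: vinylmagnesium bromide, C=C[Mg]Br
Why: Grignard addition to a Weinreb amide stops at the chelated tetrahedral adduct, and the acidic inverse quench releases the vinyl ketone without conjugate addition of the liberated amine.

Step 7
Reactants: 10 tert-butyl (3R,4R)-4-(TBS-oxy)-6-methyl-3-(prop-2-enoyl)hept-6-enoate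
Product: 11 tert-butyl 2-[(1R,6R)-6-(TBS-oxy)-4-methyl-2-oxocyclohex-3-en-1-yl]acetate
Conditions: second-generation Grubbs catalyst [RuCl2(=CHPh)(PCy3)(H2IMes)] (5 mol%), CH2Cl2 (0.01 M), 40 °C
Reagents that add atoms: none
Why: Ring-closing metathesis between the enone vinyl group and the 1,1-disubstituted alkene closes the six-membered ring and forms the trisubstituted C5=C10 enone; the neutral conditions leave the cis C7/C8 pair of this β-silyloxy ketone untouched.

Step 8
Reactants: 12 cyclobutanone
Product: 13 cyclobutanone N,N-dimethylhydrazone
Conditions: Me2NNH2, AcOH (cat.), EtOH, 60 °C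
Reagents that add atoms: N,N-dimethylhydrazine, CN(C)N
Why: Hydrazone formation; the hydrazone allows clean mono-alkylation where the cyclobutanone enolate would self-condense.

Step 9
Reactants: 13 cyclobutanone N,N-dimethylhydrazone
Product: 16 2-methylcyclobutanone (racemic), via lithium azaenolate 14 (not isolated), via methylated hydrazone 15 (not isolated)
Conditions: LDA, THF, 0 °C; MeI, −78 → 0 °C; then aqueous oxalic acid, pentane, 25 °C
Reagents that add atoms: iodomethane, CI; water, O
Why: Azaenolate alkylation gives mono-methylation, and two-phase acid hydrolysis releases the volatile ketone.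

Step 10
Reactants: 16 2-methylcyclobutanone (racemic)
Product: 17 1-methyl-2-(TBS-oxy)cyclobut-1-ene
Conditions: TBSOTf, Et3N, CH2Cl2, 0 → 25 °C
Reagents that add atoms: tert-butyldimethylsilyl triflate, CC(C)(C)[Si](C)(C)OS(=O)(=O)C(F)(F)F
Why: Soft enolisation under equilibrating conditions favours the more substituted, tetrasubstituted silyl enol ether; the stereocentre of 16 disappears, and the minor trisubstituted isomer is removed by distillation.

Step 11
Reactants: 11 tert-butyl 2-[(1R,6R)-6-(TBS-oxy)-4-methyl-2-oxocyclohex-3-en-1-yl]acetate; 17 1-methyl-2-(TBS-oxy)cyclobut-1-ene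
Product: 18 cis-anti-cis photoadduct, tert-butyl ester of the (1S,4R,5R,7R,8R,10R)-tricyclic ketone with new bonds C4–C5 and C1–C10 (TBS-oxy on C1 and C8, methyls on C4 and C10, ketone C6, acetate chain on C7)
Conditions: hν (350–366 nm, Pyrex), 17 (5 equiv), CH2Cl2, −40 °C, degassed
Reagents that add atoms: none
Why: This is an enone [2+2] photocycloaddition: the triplet enone of 11 adds to the electron-rich C1=C4 bond of 17 to give a triplet 1,4-diradical that closes after spin inversion; the closest known reactions are photoadditions of cyclohexenones to cyclobutenes and to 1,2-bis(silyloxy)cyclobutenes. The cyclobutane is closed by radical–radical coupling of the 1,4-diradical, cis at C5/C10 because a trans-fused cyclohexanone on a bicyclo[2.2.0]hexane is too strained. Regiochemistry should be head to tail: the polarised enol ether turns its oxygen-bearing carbon C1 to the β-carbon C10 and its nucleophilic carbon C4 to the α-carbon C5. C5 and C10 are set by the enone face: the C7 side chain and the C8 silyloxy group are cis and shield one face (the silyloxy group axial, 1,3 to C10), so the cyclobutene should add to the other. C1 and C4 are set by exo approach, with the CH2CH2 bridge of the cyclobutene turned away from the six-membered ring (cis-anti-cis). The step needs head-to-tail regioselectivity, which the donor polarity of the enol ether must secure against the steric cost of joining fully substituted carbons, and anti facial selectivity, which the two ring substituents secure. The four new centres are transient, but their relative configuration decides the alkene geometries in step 12 and, through the planar chirality of the enol ether, the configuration of C10 in step 17.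

Step 12
Reactants: 18 cis-anti-cis photoadduct
Product: 19 tert-butyl (7R,8R)-1,8-bis(TBS-oxy)-6-oxo-13-norgermacra-1(10),4-dien-12-oate, C4=C5 cis in the ring, C1=C10 trans in the ring (C2 and C9 on opposite sides)
Conditions: toluene (0.01 M), 150 °C, sealed base-washed tube, 2,6-di-tert-butyl-4-methylpyridine (cat.)
Reagents that add atoms: none
Why: Thermal cycloreversion of the bicyclo[2.2.0]hexane (formal retro-[2+2] through a cyclohexane-1,4-diyl) cleaves C1–C4 and C5–C10 and relieves both four-membered rings. The cyclohexanone chair that avoids the syn-diaxial C8–OTBS/C10–methyl pair puts C5–C6 axial and C10–C9 equatorial on the diyl ring, which should open to the cis C4=C5 enone and the trans C1=C10 enol ether. The tetrasubstituted trans enol ether cannot turn through the ring, so its inner face (towards C4=C5) and outer face stay fixed by the configuration of 18.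

Step 13
Reactants: 19 tert-butyl (7R,8R)-1,8-bis(TBS-oxy)-6-oxo-13-norgermacra-1(10),4-dien-12-oate
Product: 20 tert-butyl (6R,7S,8R)-1,8-bis(TBS-oxy)-6-hydroxy-13-norgermacra-1(10),4-dien-12-oate
Conditions: (R)-2-methyl-CBS-oxazaborolidine (1.0 equiv), catecholborane, toluene, −78 → −40 °C
Reagents that add atoms: none
Why: Corey–Bakshi–Shibata reduction gives 1,2-reduction of the enone under reagent control; with the alkenyl arm as the large group, the (R)-catalyst should give the 6R carbinol, trans to the C7 side chain. Catecholborane at low temperature leaves the ester, silyl ethers and alkenes alone.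

Step 14
Reactants: 20 tert-butyl (6R,7S,8R)-1,8-bis(TBS-oxy)-6-hydroxy-13-norgermacra-1(10),4-dien-12-oate
Product: 21 (6R,7S,8R)-1,8-bis(TBS-oxy)-13-norgermacra-1(10),4-dien-6,12-olide (trans-fused lactone)
Conditions: NaH (0.2 equiv), THF, 0 → 25 °C
Reagents that add atoms: none
Why: Alkoxide-catalysed intramolecular transesterification (5-exo-trig) closes the trans-fused γ-lactone, and the released tert-butoxide carries the chain; no acid is present, so the silyl enol ether is not protonated.

Step 15
Reactants: 21 (6R,7S,8R)-1,8-bis(TBS-oxy)-13-norgermacra-1(10),4-dien-6,12-olide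
Product: 23 (6R,7S,8R)-1,8-bis(TBS-oxy)-13-hydroxygermacra-1(10),4-dien-6,12-olide (C11 epimers), via lithium enolate 22 (not isolated)
Conditions: LDA, THF, −78 °C; CH2O (gas), −78 → −40 °C; NH4Cl (aq)
Reagents that add atoms: formaldehyde, C=O
Why: Aldol addition of the lactone enolate to monomeric formaldehyde; the silyl enol ether does not react with formaldehyde without a Lewis acid, and the C11 configuration is irrelevant because that centre becomes sp2.

Step 16
Reactants: 23 (6R,7S,8R)-1,8-bis(TBS-oxy)-13-hydroxygermacra-1(10),4-dien-6,12-olide (C11 epimers)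
Product: 25 (6R,7S,8R)-1,8-bis(TBS-oxy)germacra-1(10),4,11(13)-trien-6,12-olide, via mesylate 24 (not isolated)
Conditions: MsCl, Et3N, CH2Cl2, 0 °C; then DBU, 0 → 25 °C
Reagents that add atoms: none
Why: Mesylation and E1cB elimination give the α-methylene lactone from either C11 epimer.

Step 17
Reactants: 25 (6R,7S,8R)-1,8-bis(TBS-oxy)germacra-1(10),4,11(13)-trien-6,12-olide
Product: 27 (6R,7S,8R,10R)-8,10-bis(TBS-oxy)-1-oxogermacra-4,11(13)-dien-6,12-olide, via silyloxy epoxide 26 (not isolated)
Conditions: dimethyldioxirane (1.1 equiv), acetone/CH2Cl2, −78 → 0 °C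
Reagents that add atoms: dimethyldioxirane, CC1(C)OO1
Why: Rubottom oxidation: the tetrasubstituted silyl enol ether is the most electron-rich alkene and is epoxidised first, and silyl migration opens the silyloxy epoxide to the α-silyloxy ketone. Oxygen can only arrive on the outer face of the ring-locked trans enol ether, the face opposite to the former C5–C10 bond of 18, which gives 10R.

Step 18
Reactants: 27 (6R,7S,8R,10R)-8,10-bis(TBS-oxy)-1-oxogermacra-4,11(13)-dien-6,12-olide
Product: 28 (6R,7R,8R,10R)-8,10-dihydroxy-1-oxogermacra-4,11(13)-dien-6,12-olide
Conditions: HF·pyridine, pyridine, THF, 0 → 25 °C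
Reagents that add atoms: none
Why: Fluoride cleaves both Si–O bonds; buffered HF avoids the basic conditions under which the free C8 hydroxyl could attack the lactone or add to the methylene lactone.

Step 19
Reactants: 28 (6R,7R,8R,10R)-8,10-dihydroxy-1-oxogermacra-4,11(13)-dien-6,12-olide; 29 tiglic acid
Product: 31 CNP0345906.3, via mixed anhydride 30 (not isolated)
Conditions: 29, 2,4,6-trichlorobenzoyl chloride, Et3N, toluene, 25 °C; then 28, DMAP, 25 °C
Reagents that add atoms: none
Why: Yamaguchi esterification: the mixed anhydride acylates the secondary C8 hydroxyl under DMAP catalysis, the tertiary α-ketol hydroxyl is too hindered to react, and the E geometry of the tiglate is retained.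

## Compound list

1 | (R)-epichlorohydrin | ClC[C@H]1CO1 | starting material
2 | (R)-1-chloro-4-methylpent-4-en-2-ol (as magnesium alkoxide in the flask) | ClC[C@H](O)CC(C)=C | intermediate
3 | (R)-2-(2-methylprop-2-en-1-yl)oxirane | C=C(C)C[C@@H]1CO1 | intermediate
4 | methyl (R)-3-hydroxy-5-methylhex-5-enoate | COC(=O)C[C@H](O)CC(C)=C | intermediate
5 | tert-butyl bromoacetate | CC(C)(C)OC(=O)CBr | starting material
6 | dilithium alkoxide–enolate of 4 | [Li+].[Li+].COC([O-])=C[C@H]([O-])CC(C)=C | intermediate
7 | 4-tert-butyl 1-methyl (2R)-2-[(1R)-1-hydroxy-3-methylbut-3-en-1-yl]butanedioate | COC(=O)[C@H](CC(=O)OC(C)(C)C)[C@H](O)CC(C)=C | intermediate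
8 | 4-tert-butyl 1-methyl (2R)-2-[(1R)-1-(TBS-oxy)-3-methylbut-3-en-1-yl]butanedioate | COC(=O)[C@H](CC(=O)OC(C)(C)C)[C@H](O[Si](C)(C)C(C)(C)C)CC(C)=C | intermediate
9 | tert-butyl (3R,4R)-4-(TBS-oxy)-3-[methoxy(methyl)carbamoyl]-6-methylhept-6-enoate | CON(C)C(=O)[C@H](CC(=O)OC(C)(C)C)[C@H](O[Si](C)(C)C(C)(C)C)CC(C)=C | intermediate
10 | tert-butyl (3R,4R)-4-(TBS-oxy)-6-methyl-3-(prop-2-enoyl)hept-6-enoate | C=CC(=O)[C@H](CC(=O)OC(C)(C)C)[C@H](O[Si](C)(C)C(C)(C)C)CC(C)=C | intermediate
11 | tert-butyl 2-[(1R,6R)-6-(TBS-oxy)-4-methyl-2-oxocyclohex-3-en-1-yl]acetate (substituents cis) | O=C1[C@H](CC(=O)OC(C)(C)C)[C@H](O[Si](C)(C)C(C)(C)C)CC(C)=C1 | intermediate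
12 | cyclobutanone | O=C1CCC1 | starting material
13 | cyclobutanone N,N-dimethylhydrazone | CN(C)N=C1CCC1 | intermediate
14 | lithium azaenolate of 13 | [Li+].CN(C)[N-]C1=CCC1 | intermediate
15 | 2-methylcyclobutanone N,N-dimethylhydrazone (racemic) | CN(C)N=C1CCC1C | intermediate
16 | 2-methylcyclobutanone (racemic) | CC1CCC1=O | intermediate
17 | 1-methyl-2-(TBS-oxy)cyclobut-1-ene | CC1=C(O[Si](C)(C)C(C)(C)C)CC1 | intermediate
18 | cis-anti-cis photoadduct (1S,4R,5R,7R,8R,10R; bonds C1–C4, C4–C5, C5–C10, C1–C10 form the central cyclobutane; cyclobutane on the face opposite to the C7 and C8 substituents) | O=C1[C@H](CC(=O)OC(C)(C)C)[C@H](O[Si](C)(C)C(C)(C)C)C[C@]2(C)[C@H]1[C@@]1(C)CC[C@@]21O[Si](C)(C)C(C)(C)C | intermediate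
19 | tert-butyl (7R,8R)-1,8-bis(TBS-oxy)-6-oxo-13-norgermacra-1(10),4-dien-12-oate (C4=C5 cis in ring, C1=C10 trans in ring) | O=C1/C=C(/C)CC/C(O[Si](C)(C)C(C)(C)C)=C(\C)C[C@@H](O[Si](C)(C)C(C)(C)C)[C@H]1CC(=O)OC(C)(C)C | intermediate
20 | tert-butyl (6R,7S,8R)-1,8-bis(TBS-oxy)-6-hydroxy-13-norgermacra-1(10),4-dien-12-oate | O[C@@H]1/C=C(/C)CC/C(O[Si](C)(C)C(C)(C)C)=C(\C)C[C@@H](O[Si](C)(C)C(C)(C)C)[C@H]1CC(=O)OC(C)(C)C | intermediate
21 | (6R,7S,8R)-1,8-bis(TBS-oxy)-13-norgermacra-1(10),4-dien-6,12-olide | O=C1O[C@@H]2/C=C(/C)CC/C(O[Si](C)(C)C(C)(C)C)=C(\C)C[C@@H](O[Si](C)(C)C(C)(C)C)[C@H]2C1 | intermediate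
22 | lithium enolate of 21 | [Li+].[O-]C1O[C@@H]2/C=C(/C)CC/C(O[Si](C)(C)C(C)(C)C)=C(\C)C[C@@H](O[Si](C)(C)C(C)(C)C)[C@H]2C=1 | intermediate
23 | (6R,7S,8R)-1,8-bis(TBS-oxy)-13-hydroxygermacra-1(10),4-dien-6,12-olide (C11 epimers) | O=C1O[C@@H]2/C=C(/C)CC/C(O[Si](C)(C)C(C)(C)C)=C(\C)C[C@@H](O[Si](C)(C)C(C)(C)C)[C@H]2C1CO | intermediate
24 | 13-mesylate of 23 | O=C1O[C@@H]2/C=C(/C)CC/C(O[Si](C)(C)C(C)(C)C)=C(\C)C[C@@H](O[Si](C)(C)C(C)(C)C)[C@H]2C1COS(C)(=O)=O | intermediate
25 | (6R,7S,8R)-1,8-bis(TBS-oxy)germacra-1(10),4,11(13)-trien-6,12-olide | C=C1C(=O)O[C@@H]2/C=C(/C)CC/C(O[Si](C)(C)C(C)(C)C)=C(\C)C[C@@H](O[Si](C)(C)C(C)(C)C)[C@@H]12 | intermediate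
26 | (1S,6R,7S,8R,10R)-1,10-epoxy-1,8-bis(TBS-oxy)germacra-4,11(13)-dien-6,12-olide | C=C1C(=O)O[C@@H]2/C=C(/C)CC[C@@]3(O[Si](C)(C)C(C)(C)C)O[C@]3(C)C[C@@H](O[Si](C)(C)C(C)(C)C)[C@@H]12 | intermediate
27 | (6R,7S,8R,10R)-8,10-bis(TBS-oxy)-1-oxogermacra-4,11(13)-dien-6,12-olide | C=C1C(=O)O[C@@H]2/C=C(/C)CCC(=O)[C@](C)(O[Si](C)(C)C(C)(C)C)C[C@@H](O[Si](C)(C)C(C)(C)C)[C@@H]12 | intermediate
28 | (6R,7R,8R,10R)-8,10-dihydroxy-1-oxogermacra-4,11(13)-dien-6,12-olide | C=C1C(=O)O[C@@H]2/C=C(/C)CCC(=O)[C@](C)(O)C[C@@H](O)[C@@H]12 | intermediate
29 | tiglic acid, (E)-2-methylbut-2-enoic acid | C/C=C(\C)C(O)=O | starting material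
30 | tiglic 2,4,6-trichlorobenzoic anhydride | C/C=C(\C)C(=O)OC(=O)c1c(Cl)cc(Cl)cc1Cl | intermediate
31 | CNP0345906.3, (6R,7R,8R,10R)-10-hydroxy-1-oxo-8-tigloyloxygermacra-4Z,11(13)-dien-6,12-olide | C=C1C(=O)O[C@@H]2/C=C(/C)CCC(=O)[C@](C)(O)C[C@@H](OC(=O)/C(C)=C/C)[C@@H]12 | target

## Step count and least certain steps

Total step count: 19. Longest linear sequence: 16 steps (steps 1–7 and 11–19); steps 8–10 are a three-step side branch.

**Step 11 (key step).** The most likely failure is that the triplet enone does not add cleanly head to tail to the fully substituted silyl enol ether. Three contiguous quaternary carbons are formed, so the bulk of the silyloxy group may push the addition head to head, or slow it enough for enone dimerisation and hydrogen abstraction to compete. Leakage in facial selectivity would pass on to C10. As a fallback, the smaller trimethylsilyl donor is used, the partner class for which enone photoadditions are best documented, and the silyl group is exchanged afterwards. The fallback sets out from 16 and 11. Ketone 16 is converted with TMSCl, NaI and Et3N in MeCN into 1-methyl-2-(trimethylsilyloxy)cyclobut-1-ene F1. Irradiation of 11 with F1 as in step 11 gives the trimethylsilyl photoadduct F2. Citric acid in methanol at 0 °C frees the tertiary cyclobutanol F3 without touching the secondary TBS ether or the C7 centre, and TBSOTf with 2,6-lutidine returns the route to 18.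

**Step 12.** Two processes may go wrong. The flattened cyclohexanone may only weakly prefer the chair that leads to the cis C4=C5/trans C1=C10 pair, which would erode the geometry and with it the relay to C10. Heating may also bring on Cope rearrangement of the 1,5-diene, or scission of the other cyclobutane bond to a divinylcyclohexanone. As a fallback, the order of ring opening and reduction is reversed. The fallback sets out from 18. NaBH4 in MeOH at −20 °C, with hydride expected on the face opposite to the cyclobutane, gives the tricyclic alcohol F4. Its sp3 C6 restores a true chair in which the syn-diaxial silyloxy/methyl clash fully disfavours the wrong conformer, and it removes the heat-sensitive β-silyloxy ketone. Heating F4 in toluene at 170–180 °C with short contact time (flow) opens it to 20, where the route is rejoined. The price is a higher temperature, because the forming C4=C5 bond is no longer conjugated.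

**Step 13.** The ten-membered ring may expose only one face of the C6 carbonyl and override the catalyst, so hydride delivery may give the C6 epimer (hydroxyl cis to the C7 side chain). As a fallback, the substrate-controlled alcohol is accepted and the lactone is closed with inversion. The fallback sets out from 19. Luche reduction (NaBH4, CeCl3·7H2O, MeOH, −78 °C) gives the 6S alcohol F5. MsCl and Et3N in CH2Cl2 at −20 → 25 °C give the allylic mesylate F6. The carbonyl oxygen of the neighbouring tert-butyl ester displaces the mesylate from the back (5-exo), and the resulting alkoxycarbenium ion loses 2-methylpropene, giving the trans-fused lactone 21, where the route is rejoined.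

**Step 17.** The silyloxy epoxide opens through a silyloxy-stabilised cation at C1 that faces the C4=C5 alkene across the ring. Transannular cyclisation may therefore compete with silyl migration, and excess oxidant may epoxidise C4=C5. As a fallback, the enol ether is dihydroxylated instead of epoxidised, so no cation is formed. The fallback sets out from 25. OsO4 (cat.) with N-methylmorpholine N-oxide in acetone/water at 0 °C attacks the same outer face of the most electron-rich alkene, and the silyl hemiketal collapses to the α-hydroxy ketone F7 (C10 hydroxyl free, C8 still silylated). HF·pyridine as in step 18 then gives 28, where the route is rejoined.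

## Further compounds

F1 | step 11 | 1-methyl-2-(trimethylsilyloxy)cyclobut-1-ene | CC1=C(O[Si](C)(C)C)CC1
F2 | step 11 | photoadduct as 18 with trimethylsilyloxy on C1 | O=C1[C@H](CC(=O)OC(C)(C)C)[C@H](O[Si](C)(C)C(C)(C)C)C[C@]2(C)[C@H]1[C@@]1(C)CC[C@@]21O[Si](C)(C)C
F3 | step 11 | photoadduct as 18 with free hydroxyl on C1 | O=C1[C@H](CC(=O)OC(C)(C)C)[C@H](O[Si](C)(C)C(C)(C)C)C[C@]2(C)[C@H]1[C@@]1(C)CC[C@@]21O
F4 | step 12 | C6 alcohol of 18 (hydroxyl cis to the cyclobutane, trans to the C7 side chain) | O[C@H]1[C@H](CC(=O)OC(C)(C)C)[C@H](O[Si](C)(C)C(C)(C)C)C[C@]2(C)[C@H]1[C@@]1(C)CC[C@@]21O[Si](C)(C)C(C)(C)C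
F5 | step 13 | C6 epimer of 20 (6S) | O[C@H]1/C=C(/C)CC/C(O[Si](C)(C)C(C)(C)C)=C(\C)C[C@@H](O[Si](C)(C)C(C)(C)C)[C@H]1CC(=O)OC(C)(C)C
F6 | step 13 | mesylate of F5 | CS(=O)(=O)O[C@H]1/C=C(/C)CC/C(O[Si](C)(C)C(C)(C)C)=C(\C)C[C@@H](O[Si](C)(C)C(C)(C)C)[C@H]1CC(=O)OC(C)(C)C
F7 | step 17 | (6R,7S,8R,10R)-8-(TBS-oxy)-10-hydroxy-1-oxogermacra-4,11(13)-dien-6,12-olide | C=C1C(=O)O[C@@H]2/C=C(/C)CCC(=O)[C@](C)(O)C[C@@H](O[Si](C)(C)C(C)(C)C)[C@@H]12
A1 | alternative 1 | ten-membered dienone from the anionic oxy-Cope ring expansion (C6 ketone, C8 p-methoxybenzyl ether) | O=C1C[C@H](OCc2ccc(OC)cc2)C/C(C)=C/CC/C(C)=C\1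
A2 | alternative 2 | trans-lactone-fused cyclodecene with C1/C10 acetonide and C8 silyl ether | O=C1C[C@H]2[C@H](O1)/C=C(/C)CC[C@H]3OC(C)(C)O[C@]3(C)C[C@H]2O[Si](C)(C)C(C)(C)C
A3 | alternative 3 | exo furan–aldehyde photoadduct (2,7-dioxabicyclo[3.2.0]hept-3-ene) | C1=CO[C@H]2O[C@H](C[C@@]3(C)OC(C)(C)O[C@@H]3CCC(C)=C)[C@@H]12
A4 | alternative 3 | furan | c1ccoc1
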